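All runs are calculated for an exercise, noise included.

- The vessel holds a stirred first phase together with a second phase, and its two earlier runs differ in the protic impurity, so the flask asked about lies between them in that charge.

common to all: substrate 0.50 M

| charge | reagent in the second phase | protic impurity | remark | time | volume of the second phase over the first |
|---|---|---|---|---|---|
| epsilon | 1.5 equiv | 0.34 M | run made earlier |  |  |
| gamma | 1.5 equiv | 0.75 M | run made earlier |  |  |
| flask | 1.50 equiv | 0.500 M |  | 5.0 h | 0.25 |

| run | time / h | target / % | crystals / % | substrate / % |
|---|---|---|---|---|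
| epsilon | 0.500 | 1.0 | 0 | 99.4 |
| epsilon | 0.833 | 1.7 | 0 | 98.3 |
| epsilon | 1.33 | 3.2 | 0.6 | 96.7 |
| epsilon | 2.00 | 4.9 | 0.4 | 94.7 |
| epsilon | 4.00 | 10.7 | 0.3 | 89.3 |
| epsilon | 6.00 | 16.3 | 0 | 83.2 |
| gamma | 1.00 | 1.4 | 0.3 | 98.8 |
| gamma | 2.00 | 2.0 | 0 | 97.9 |
| gamma | 3.00 | 4.0 | 0 | 95.9 |
| gamma | 4.00 | 5.1 | 0 | 94.9 |
| gamma | 5.00 | 6.8 | 0.2 | 93.8 |
| gamma | 6.00 | 6.8 | 0 | 92.8 |

(standard deviation of a reading: 0.3 percentage points)

- target is meant together with its crystals
- in the second phase: reagent in the second phase; everything else is in the first
- charges count per volume of the first phase; a concentration in a rate is the amount of a species over the volume of its own phase; every rate counts per litre of the first phase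
- solid, in amounts per volume of the solution: crystals
- the earlier runs hold the two phases in the same ratio of volumes as the flask asked about

- the target and crystals together standing at 5.0 h, as a percentage of the substrate charged
- concentration of target in solution at 5.0 h, in percent of saturation

- Working with the fraction of substrate left, minus its logarithm over the time gives a rate constant of 0.0307 h⁻¹ at epsilon's last reading and 0.0125 h⁻¹ at gamma's.
- Multiplied by the charged c(protic impurity), these readings become 0.0104 M h⁻¹ and 0.00934 M h⁻¹, and their mean 0.00988 M h⁻¹ is carried on as g, the impurity-weighted rate constant, for flasks with these substrate and reagent charges and this ratio of phases.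
- The reckoning here, which is not the forecast's, divides g by the flask's 0.500 M, so its substrate starts to go at a pseudo-first-order constant of 0.0198 h⁻¹, the impurity charge putting a factor 0.680 on the rate at epsilon's charge.
- The substrate's own loss then puts a factor 0.906 on the flask's rate by 5.0 h, so 9.41% is made, less than the 9.90% of an unslowed rate.
- Epsilon's last reading shows 16.3% of target with 0% of crystals, so the target reckoned here for the flask at 5.0 h comes to about 57.7% of that reading, an estimated ceiling on its percent of saturation that carries the scatter of the reading.
- The forecast gives 9.1% and 35%, saying “no crystallisation is evident”.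

- The flask gives 9.34% and 22.2%, and its c(reagent in the reaction phase) reads 0.0106 M at 0.500 h and 0.0110 M at 5.00 h. Carried to 10.0 h, g gives 17.9%, and the flask then holds 18.0%.

    reagent in the reaction phase ⇌ reagent in the second phase, rate k1*([reagent in the reaction phase] - [reagent in the second phase]/K1) per volume of the first phase (partition coefficient = 33.8, kL = 0.0235 min⁻¹)
    reagent in the reaction phase + protic impurity → quenched reagent (k = 0.312 M⁻¹ min⁻¹)
    substrate + reagent in the reaction phase → target (k = 0.0307 M⁻¹ min⁻¹)
    crystals ⇌ target, rate k4*(cs4 - [target]) while solid is left; crystals form when [target] > cs4 (solubility = 0.210 M, k = 0.689 min⁻¹)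

- In the neighbour flask charged with 1.2 M of protic impurity, g gives a constant of 0.00823 h⁻¹ and so 4.03% of target at 5.0 h; the computed neighbour holds 3.72%.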